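**Plan**
Retrosynthesis: ring C is cut at O1–C2 and its C4 carbonyl is traced back to a C4–N group. This turns C4–C3–C2 into C3–C4–C5 of a 3,5-diarylisoxazole. That ring is then cut at C4–C3 and at O–C2 into an aryl nitrile oxide (ring A plus C4) and an arylacetylene (C3, C2 and ring B).
Enabling feature: C4, C3 and C2 of ring C form a three-carbon chain with a heteroatom at each end, held between C4a of ring A and C1' of ring B. This is the substitution pattern of a 3,5-diarylisoxazole.
Forward: C4 is placed on ring A by ortho-formylation and the phenol (future O1) is benzylated. The aldehyde goes through the oxime to the hydroximoyl chloride, and the isoxazole forms by [3+2] cycloaddition. The isoxazole is opened by hydrogenolysis, and ring C closes last through O1–C2 in acid.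
Stereochemistry: the target has no stereocentre. The E oxime, Z hydroximoyl chloride and Z enaminoketone are thermodynamic geometries that disappear along the route.

Key step: step 5

Remark: flavone numbering (O1, C2, C3, C4, C4a, C5 to C8, C8a, ring B primed) is used for the future atoms. 2,3,4-Trimethoxyphenol, benzyl bromide and 4-ethynyl-1,2-dimethoxybenzene are taken as catalogue chemicals.

Step 1
Reactants: 1 2,3,4-trimethoxyphenol
Product: 2 2-hydroxy-3,4,5-trimethoxybenzaldehyde
Conditions: MgCl2, Et3N, (CH2O)n, MeCN, reflux; then 1 M HCl
Reagents that add atoms: paraformaldehyde (source of formaldehyde), C=O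
Why: Magnesium-mediated ortho-formylation of a phenol (Casnati–Skattebøl reaction), in which formaldehyde bound to the phenoxide magnesium is delivered only to an ortho carbon, 1 has a single free ortho position (the other carries OMe), and a second formaldehyde accepts hydride to raise the benzylic alkoxide stage to the aldehyde.

Step 2
Reactants: 2 2-hydroxy-3,4,5-trimethoxybenzaldehyde; 3 benzyl bromide
Product: 4 2-(benzyloxy)-3,4,5-trimethoxybenzaldehyde
Conditions: K2CO3, DMF, 60 °C
Reagents that add atoms: none
Why: Williamson ether synthesis in which K2CO3 in DMF deprotonates the chelated salicylaldehyde phenol and the benzylic bromide alkylates it by SN2, masking the future O1 against NCS and against addition to the nitrile oxide with a group that later leaves in the same hydrogenolysis that opens the isoxazole.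

Step 3
Reactants: 4 2-(benzyloxy)-3,4,5-trimethoxybenzaldehyde
Product: 5 (E)-2-(benzyloxy)-3,4,5-trimethoxybenzaldehyde oxime
Conditions: NH2OH·HCl, NaOAc, EtOH–H2O, rt
Reagents that add atoms: hydroxylamine hydrochloride, Cl.NO
Why: Oxime condensation of an aromatic aldehyde under acetate buffer, which should give the thermodynamically preferred E isomer, while the ethers of 4 do not react with hydroxylamine.

Step 4
Reactants: 5 (E)-2-(benzyloxy)-3,4,5-trimethoxybenzaldehyde oxime
Product: 6 (Z)-2-(benzyloxy)-N-hydroxy-3,4,5-trimethoxybenzimidoyl chloride
Conditions: NCS (1.0 equiv), DMF, 0 °C to rt; aqueous work-up, used without chromatography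
Reagents that add atoms: N-chlorosuccinimide, O=C1CCC(=O)N1Cl
Why: Chlorination of an aldoxime with NCS in DMF, the standard entry to benzohydroximoyl chlorides, where one equivalent at low temperature favours the oxime CH over the single ring CH flanked by two substituents, and the Z chloride (Cl and OH on the same side) is the stable isomer.

Step 5
Reactants: 6 (Z)-2-(benzyloxy)-N-hydroxy-3,4,5-trimethoxybenzimidoyl chloride; 7 4-ethynyl-1,2-dimethoxybenzene
Product: 9 3-[2-(benzyloxy)-3,4,5-trimethoxyphenyl]-5-(3,4-dimethoxyphenyl)isoxazole, via aryl nitrile oxide 8 (not isolated)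
Conditions: 7 (1.3 equiv), Et3N (1.1 equiv, syringe pump over several hours), CH2Cl2, 0 °C to rt
Reagents that add atoms: none
Why: Et3N removes HCl from 6 (1,3-dehydrochlorination) and releases nitrile oxide 8 at a low stationary concentration, and 8 adds to the terminal alkyne 7 in a concerted but asynchronous suprafacial [3+2] process. The closest known reaction type is the Huisgen 1,3-dipolar cycloaddition of aryl nitrile oxides to arylacetylenes, which delivers 3,5-diarylisoxazoles. The isoxazole ring closes intermolecularly in a three-atom plus two-atom mode, the dipole carbon bonding to the unsubstituted alkyne carbon (the future C4–C3 bond) and the dipole oxygen to the aryl-bearing alkyne carbon (the future C2–O bond). No stereocentre is created, and the product is aromatic, so the addition is irreversible. The step needs regioselectivity, which the substrates supply because the bulky carbon end of the dipole avoids the substituted alkyne carbon and because the larger HOMO coefficient of the electron-rich alkyne lies on its terminal carbon and matches the larger LUMO coefficient on the dipole carbon. It also needs the cycloaddition to outrun self-dimerisation of 8, which is secured by slow addition of the base, an excess of 7 and the ortho-benzyloxy group that shields the nitrile oxide carbon.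

Step 6
Reactants: 9 3-[2-(benzyloxy)-3,4,5-trimethoxyphenyl]-5-(3,4-dimethoxyphenyl)isoxazole
Product: 11 (Z)-3-amino-1-(3,4-dimethoxyphenyl)-3-(2-hydroxy-3,4,5-trimethoxyphenyl)prop-2-en-1-one, via phenolic isoxazole 10 (not isolated)
Conditions: H2 (3 atm), 10% Pd/C, EtOH–EtOAc, rt
Reagents that add atoms: none
Why: Catalytic hydrogenolysis on palladium, in which the benzylic C–O bond should go first and the weak isoxazole N–O bond second, whereas the resulting enaminoketone is a vinylogous amide held Z by an N–H···O=C hydrogen bond and resists further reduction, and the aryl methyl ethers are inert.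

Step 7
Reactants: 11 (Z)-3-amino-1-(3,4-dimethoxyphenyl)-3-(2-hydroxy-3,4,5-trimethoxyphenyl)prop-2-en-1-one
Product: 13 2-(3,4-dimethoxyphenyl)-6,7,8-trimethoxy-4H-chromen-4-one, via 1,3-diketone 12 (not isolated)
Conditions: AcOH–3 M aq. HCl, 90 °C
Reagents that add atoms: water, O
Why: Acid hydrolysis of the vinylogous amide (C3 protonation, water addition at C4, loss of ammonia) gives the o-hydroxyaryl 1,3-diketone 12, which then undergoes the acid-catalysed cyclodehydration known as the last stage of the Baker–Venkataraman flavone synthesis, a 6-exo-trig attack of the C8a phenol on the ring B carbonyl (O1–C2) followed by loss of water, under conditions that leave aryl methyl ethers intact.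

**Compound list**
1 | 2,3,4-trimethoxyphenol | Oc1ccc(OC)c(OC)c1OC | starting material
2 | 2-hydroxy-3,4,5-trimethoxybenzaldehyde | O=Cc1cc(OC)c(OC)c(OC)c1O | intermediate
3 | benzyl bromide | BrCc1ccccc1 | starting material
4 | 2-(benzyloxy)-3,4,5-trimethoxybenzaldehyde | O=Cc1cc(OC)c(OC)c(OC)c1OCc1ccccc1 | intermediate
5 | (E)-2-(benzyloxy)-3,4,5-trimethoxybenzaldehyde oxime | O/N=C/c1cc(OC)c(OC)c(OC)c1OCc1ccccc1 | intermediate
6 | (Z)-2-(benzyloxy)-N-hydroxy-3,4,5-trimethoxybenzimidoyl chloride | O/N=C(\Cl)c1cc(OC)c(OC)c(OC)c1OCc1ccccc1 | intermediate
7 | 4-ethynyl-1,2-dimethoxybenzene | C#Cc1ccc(OC)c(OC)c1 | starting material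
8 | 2-(benzyloxy)-3,4,5-trimethoxybenzonitrile oxide | [O-][N+]#Cc1cc(OC)c(OC)c(OC)c1OCc1ccccc1 | intermediate
9 | 3-[2-(benzyloxy)-3,4,5-trimethoxyphenyl]-5-(3,4-dimethoxyphenyl)isoxazole | COc1ccc(-c2cc(-c3cc(OC)c(OC)c(OC)c3OCc3ccccc3)no2)cc1OC | intermediate
10 | 5-(3,4-dimethoxyphenyl)-3-(2-hydroxy-3,4,5-trimethoxyphenyl)isoxazole | COc1ccc(-c2cc(-c3cc(OC)c(OC)c(OC)c3O)no2)cc1OC | intermediate
11 | (Z)-3-amino-1-(3,4-dimethoxyphenyl)-3-(2-hydroxy-3,4,5-trimethoxyphenyl)prop-2-en-1-one | N/C(=C\C(=O)c1ccc(OC)c(OC)c1)c1cc(OC)c(OC)c(OC)c1O | intermediate
12 | 1-(3,4-dimethoxyphenyl)-3-(2-hydroxy-3,4,5-trimethoxyphenyl)propane-1,3-dione | O=C(CC(=O)c1ccc(OC)c(OC)c1)c1cc(OC)c(OC)c(OC)c1O | intermediate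
13 | 2-(3,4-dimethoxyphenyl)-6,7,8-trimethoxy-4H-chromen-4-one (6,7,8,3',4'-pentamethoxyflavone) | COc1ccc(-c2cc(=O)c3cc(OC)c(OC)c(OC)c3o2)cc1OC | target

Total step count: 7. Longest linear sequence: 7 steps (1 to 13). Compounds 3 and 7 are bought and enter directly.

**Steps most likely to fail**

Step 4: electrophilic chlorination of the tetra-oxygenated ring A at its one free C–H (future C5) may compete with chlorination at the oxime carbon. The fallback sets out from 5 and rejoins the route at 9. The aldoxime is dehydrogenated with (diacetoxyiodo)benzene, a trivalent iodine oxidant, in MeOH with catalytic TFA at rt in the presence of alkyne 7. Nitrile oxide 8 then forms directly and is trapped as it appears. No chlorine electrophile is present and 6 is bypassed. This detour makes no compound outside the list (F0).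

Step 5: self-dimerisation of the dipole may outrun its addition to the only moderately reactive arylacetylene. The fallback sets out from 6 and rejoins the route at 9. The dipolarophile is changed to the more reactive purchased alkene 4-ethenyl-1,2-dimethoxybenzene F1, under the same slow release of 8 with Et3N in CH2Cl2. With the same regiochemical bias this should give racemic 3-[2-(benzyloxy)-3,4,5-trimethoxyphenyl]-5-(3,4-dimethoxyphenyl)-4,5-dihydroisoxazole F2. F2 is then dehydrogenated to the aromatic isoxazole with activated MnO2 in toluene at reflux.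

Step 6: the two hydrogenolyses run at different rates. N–O cleavage may stall after debenzylation, or forcing conditions may begin to saturate the enaminoketone. The fallback sets out from 9 and rejoins the route at 11. The N–O bond is cleaved first, without hydrogen gas, by Mo(CO)6 in MeCN–H2O at reflux (electron transfer from zerovalent molybdenum bound at nitrogen). This gives (Z)-3-amino-3-[2-(benzyloxy)-3,4,5-trimethoxyphenyl]-1-(3,4-dimethoxyphenyl)prop-2-en-1-one F3. The benzyl ether alone is then removed by mild transfer hydrogenolysis (10% Pd/C, ammonium formate, EtOH, rt).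

**Further compounds**
F0 | step 4 | none | none
F1 | step 5 | 4-ethenyl-1,2-dimethoxybenzene (3,4-dimethoxystyrene; purchased) | C=Cc1ccc(OC)c(OC)c1
F2 | step 5 | 3-[2-(benzyloxy)-3,4,5-trimethoxyphenyl]-5-(3,4-dimethoxyphenyl)-4,5-dihydroisoxazole (racemic at C5) | COc1ccc(C2CC(c3cc(OC)c(OC)c(OC)c3OCc3ccccc3)=NO2)cc1OC
F3 | step 6 | (Z)-3-amino-3-[2-(benzyloxy)-3,4,5-trimethoxyphenyl]-1-(3,4-dimethoxyphenyl)prop-2-en-1-one | N/C(=C\C(=O)c1ccc(OC)c(OC)c1)c1cc(OC)c(OC)c(OC)c1OCc1ccccc1
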